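## Retrosynthetic overview

- The strategy rests on the 4-hydroxy-2-pyrone ring (O1, C2=O, C3 carrying the bridge CH2, C4–OH, C5–Me, C6–Et). It is cut at O1–C2 and at C3–C4 into a 3-arylpropanoyl unit (C2, C3, bridge carbon) and methyl 2-methyl-3-oxopentanoate (C4, C5, C6, O1).
- Forward, O1–C2 is made first as a (Z)-enol ester. The pyrone, the only ring built in the route, is then closed at carbon (C3–C4) by a Dieckmann-type cyclisation, and the two MOM ethers are removed last.
- The 3-arylpropanoic acid comes from the fully substituted benzaldehyde by reductive alkylation of Meldrum's acid and decarboxylation.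
- The hexasubstituted benzene comes from 5-methoxyresorcinol. The bis-MOM ether is metalated and prenylated between the two MOM ethers, which makes the two remaining ring positions equivalent. A second metalation and acylation with the Weinreb amide of (R)-2-methylbutanoic acid follows, then MOM removal, formylation of the last ring C–H and MOM re-protection.

Key step: step 11

Assumption: (R)-2-methylbutanoic acid is used in high enantiomeric purity; keto ester 19 is used as the racemate because its stereocentre becomes an alkene carbon in step 10.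

## Route

Step 1
Reactants: 1 5-methoxyresorcinol
Product: 2 1-methoxy-3,5-bis(methoxymethoxy)benzene
Conditions: NaH, MOMCl, DMF, 0 °C → rt
Reagents that add atoms: chloromethyl methyl ether, COCCl
Why: Williamson-type O-alkylation of the bis-phenoxide with the reactive alpha-chloro ether should protect both phenols and install the two directing groups needed for the metalations.

Step 2
Reactants: 2 1-methoxy-3,5-bis(methoxymethoxy)benzene; 3 prenyl bromide (1-bromo-3-methylbut-2-ene)
Product: 5 5-methoxy-1,3-bis(methoxymethoxy)-2-(3-methylbut-2-en-1-yl)benzene, via aryllithium 4 (not isolated)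
Conditions: n-BuLi, THF, 0 °C → rt; then CuI (10 mol %), 3, −20 °C → rt
Reagents that add atoms: none
Why: Directed ortho-metalation should occur at the one C–H flanked by two chelating OCH2OMe groups (a stronger director than OMe), and copper-catalysed SN2 coupling of the aryllithium with the primary allylic bromide should give the linear prenyl group, leaving a symmetrical arene whose two remaining ring positions are equivalent.

Step 3
Reactants: 6 (R)-2-methylbutanoic acid
Product: 8 (2R)-N-methoxy-N,2-dimethylbutanamide, via acyl imidazole 7 (not isolated)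
Conditions: CDI, CH2Cl2, rt; then MeNHOMe·HCl, rt
Reagents that add atoms: N,O-dimethylhydroxylamine hydrochloride, CNOC.Cl
Why: Carbonyldiimidazole activation and aminolysis (amide coupling) proceed without enolisation of the alpha-branched acid, so the R stereocentre taken from 6 should be carried over unchanged.

Step 4
Reactants: 5 5-methoxy-1,3-bis(methoxymethoxy)-2-(3-methylbut-2-en-1-yl)benzene; 8 (2R)-N-methoxy-N,2-dimethylbutanamide
Product: 10 (2R)-1-[6-methoxy-2,4-bis(methoxymethoxy)-3-(3-methylbut-2-en-1-yl)phenyl]-2-methylbutan-1-one, via aryllithium 9 (not isolated)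
Conditions: n-BuLi, TMEDA, THF, −20 → 0 °C; then 8, −78 → 0 °C; then H2O
Reagents that add atoms: none
Why: A second directed ortho-metalation should take place at either of the two equivalent ring C–H bonds flanked by OCH2OMe and OMe, and addition of the aryllithium to the Weinreb amide gives a chelated tetrahedral adduct that releases the ketone only on work-up (Weinreb ketone synthesis), so over-addition is excluded and the stereocentre from 6 is never exposed to base as a ketone.

Step 5
Reactants: 10 (2R)-1-[6-methoxy-2,4-bis(methoxymethoxy)-3-(3-methylbut-2-en-1-yl)phenyl]-2-methylbutan-1-one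
Product: 11 (2R)-1-[2,4-dihydroxy-6-methoxy-3-(3-methylbut-2-en-1-yl)phenyl]-2-methylbutan-1-one
Conditions: 3 M aq. HCl, MeOH, rt → 40 °C
Reagents that add atoms: none
Why: Acid-catalysed acetal exchange with methanol should remove both methoxymethyl groups as dimethoxymethane under dilute, near-ambient conditions of the kind used to unmask ortho-prenyl phenols without chroman formation, freeing the phenols that activate the ring for formylation.

Step 6
Reactants: 11 (2R)-1-[2,4-dihydroxy-6-methoxy-3-(3-methylbut-2-en-1-yl)phenyl]-2-methylbutan-1-one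
Product: 12 2,4-dihydroxy-6-methoxy-5-[(2R)-2-methylbutanoyl]-3-(3-methylbut-2-en-1-yl)benzaldehyde
Conditions: POCl3, DMF, EtOAc, 0 °C → rt; then ice-water
Reagents that add atoms: N,N-dimethylformamide, CN(C)C=O; water, O
Why: Vilsmeier–Haack formylation, well established for acylphloroglucinols, can only attack the single unsubstituted ring carbon (ortho to the 4-OH, para to the 2-OH), and the base-free medium should leave the ketone stereocentre untouched while the isolated trisubstituted alkene is too unreactive toward the chloroiminium ion at this temperature.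

Step 7
Reactants: 12 2,4-dihydroxy-6-methoxy-5-[(2R)-2-methylbutanoyl]-3-(3-methylbut-2-en-1-yl)benzaldehyde
Product: 13 6-methoxy-2,4-bis(methoxymethoxy)-5-[(2R)-2-methylbutanoyl]-3-(3-methylbut-2-en-1-yl)benzaldehyde
Conditions: MOMCl, K2CO3, DMF, 0 °C → rt
Reagents that add atoms: chloromethyl methyl ether, COCCl
Why: O-Alkylation of the two acidic, hydrogen-bonded phenols with the alpha-chloro ether under carbonate base, too weak to enolise the ketone, should restore protection that is stable to amide bases and prevents lactonisation of the later propanoic acid onto the neighbouring phenol.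

Step 8
Reactants: 13 6-methoxy-2,4-bis(methoxymethoxy)-5-[(2R)-2-methylbutanoyl]-3-(3-methylbut-2-en-1-yl)benzaldehyde; 14 Meldrum's acid (2,2-dimethyl-1,3-dioxane-4,6-dione)
Product: 16 5-{[6-methoxy-2,4-bis(methoxymethoxy)-5-((2R)-2-methylbutanoyl)-3-(3-methylbut-2-en-1-yl)phenyl]methyl}-2,2-dimethyl-1,3-dioxane-4,6-dione, via arylidene Meldrum's acid 15 (not isolated)
Conditions: Hantzsch ester, L-proline (20 mol %), EtOH, rt
Reagents that add atoms: none
Why: Proline-catalysed Knoevenagel condensation followed in the same flask by conjugate hydride transfer from the dihydropyridine (three-component reductive alkylation) should add the two-carbon unit chemoselectively, since the hindered ketone does not condense and the isolated alkene is not reduced.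

Step 9
Reactants: 16 5-{[6-methoxy-2,4-bis(methoxymethoxy)-5-((2R)-2-methylbutanoyl)-3-(3-methylbut-2-en-1-yl)phenyl]methyl}-2,2-dimethyl-1,3-dioxane-4,6-dione
Product: 17 3-[6-methoxy-2,4-bis(methoxymethoxy)-5-((2R)-2-methylbutanoyl)-3-(3-methylbut-2-en-1-yl)phenyl]propanoic acid
Conditions: DMF–H2O (10:1), 100 °C
Reagents that add atoms: water, O
Why: Hydrolytic opening of the dioxanedione with loss of acetone and thermal decarboxylation of the resulting malonic acid should give the propanoic acid in a neutral medium that contains neither a base able to enolise the ketone nor an acid strong enough to cleave the MOM ethers.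

Step 10
Reactants: 17 3-[6-methoxy-2,4-bis(methoxymethoxy)-5-((2R)-2-methylbutanoyl)-3-(3-methylbut-2-en-1-yl)phenyl]propanoic acid; 19 methyl 2-methyl-3-oxopentanoate
Product: 21 methyl (2Z)-3-({3-[6-methoxy-2,4-bis(methoxymethoxy)-5-((2R)-2-methylbutanoyl)-3-(3-methylbut-2-en-1-yl)phenyl]propanoyl}oxy)-2-methylpent-2-enoate, via acid chloride 18 (not isolated), via lithium enolate 20 (not isolated)
Conditions: 17, Me2C=C(Cl)NMe2 (1.05 equiv), CH2Cl2, 0 °C → rt; 19 (1.2 equiv), LiN(SiMe3)2 (1.1 equiv), THF, −78 °C; then combine, −78 → 0 °C
Reagents that add atoms: none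
Why: The acid is converted to its chloride under neutral conditions (alpha-chloro enamine, no HCl), and the hard acyl chloride should acylate the lithium-chelated, U-shaped enolate of the alpha-substituted keto ester at oxygen (enolate O-acylation), because C-acylation would build a quaternary centre and the chelate holds the acyloxy and methoxycarbonyl groups cis, which is the Z alkene.

Step 11
Reactants: 21 methyl (2Z)-3-({3-[6-methoxy-2,4-bis(methoxymethoxy)-5-((2R)-2-methylbutanoyl)-3-(3-methylbut-2-en-1-yl)phenyl]propanoyl}oxy)-2-methylpent-2-enoate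
Product: 22 6-ethyl-4-hydroxy-3-{[6-methoxy-2,4-bis(methoxymethoxy)-5-((2R)-2-methylbutanoyl)-3-(3-methylbut-2-en-1-yl)phenyl]methyl}-5-methyl-2H-pyran-2-one
Conditions: LiN(SiMe3)2 (2.2 equiv), THF, −78 → −20 °C; then cold 0.5 M aq. HCl
Reagents that add atoms: none
Why: Proposed new method: the amide base should remove a proton from the CH2 next to the enol-ester carbonyl (future C3), the ester enolate then attacks the methyl ester carbonyl that the Z alkene places within reach, methoxide leaves, and the resulting pyran-2,4-dione is deprotonated to the aromatic lithium pyronate, which drives the sequence forward. The closest known reactions are the intramolecular Claisen closure of methyl O-acylsalicylates to 4-hydroxycoumarins, the Dieckmann closure of beta-acyloxy esters to 4-hydroxy-5,6-dihydro-2-pyranones and the Lacey–Dieckmann route to tetronic acids; an acyclic tetrasubstituted enol ester has not been used as the substrate. The pyrone ring closes in a 6-(enolexo)-exo-trig mode with C3–C4 as the new bond, and no stereocentre is created. The step needs enolisation at C3 and not at the alpha carbon of the aryl ketone, which should be secured kinetically at low temperature because the CH2 is unhindered and activated by the enol-ester carbonyl, whereas the ketone alpha C–H is tertiary and screened by the twisted ring carrying two ortho oxygen substituents. It also needs ring closure to outrun loss of the keto-ester enolate from the C3 enolate (ketene formation), which the intramolecular, geometrically pre-organised attack and the low temperature favour, and which is partly harmless because recapture of the ketene at oxygen returns 21.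

Step 12
Reactants: 22 6-ethyl-4-hydroxy-3-{[6-methoxy-2,4-bis(methoxymethoxy)-5-((2R)-2-methylbutanoyl)-3-(3-methylbut-2-en-1-yl)phenyl]methyl}-5-methyl-2H-pyran-2-one
Product: 23 3-{[2,4-dihydroxy-6-methoxy-5-((2R)-2-methylbutanoyl)-3-(3-methylbut-2-en-1-yl)phenyl]methyl}-6-ethyl-4-hydroxy-5-methyl-2H-pyran-2-one (CNP0233274.1)
Conditions: 3 M aq. HCl, MeOH, rt → 40 °C
Reagents that add atoms: none
Why: Acid-catalysed acetal exchange with methanol should cleave both methoxymethyl ethers under the same mild conditions as step 5, which are expected to spare the prenyl group, the hydroxypyrone and the ketone stereocentre.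

## Compound list

1 | 5-methoxyresorcinol | COc1cc(O)cc(O)c1 | starting material
2 | 1-methoxy-3,5-bis(methoxymethoxy)benzene | COCOc1cc(OC)cc(OCOC)c1 | intermediate
3 | prenyl bromide (1-bromo-3-methylbut-2-ene) | CC(C)=CCBr | starting material
4 | [4-methoxy-2,6-bis(methoxymethoxy)phenyl]lithium | [Li]c1c(OCOC)cc(OC)cc1OCOC | intermediate
5 | 5-methoxy-1,3-bis(methoxymethoxy)-2-(3-methylbut-2-en-1-yl)benzene | COCOc1cc(OC)cc(OCOC)c1CC=C(C)C | intermediate
6 | (R)-2-methylbutanoic acid | OC(=O)[C@H](C)CC | starting material
7 | (2R)-1-(imidazol-1-yl)-2-methylbutan-1-one | O=C(n1ccnc1)[C@H](C)CC | intermediate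
8 | (2R)-N-methoxy-N,2-dimethylbutanamide | CON(C)C(=O)[C@H](C)CC | intermediate
9 | [6-methoxy-2,4-bis(methoxymethoxy)-3-(3-methylbut-2-en-1-yl)phenyl]lithium | COc1cc(OCOC)c(CC=C(C)C)c(OCOC)c1[Li] | intermediate
10 | (2R)-1-[6-methoxy-2,4-bis(methoxymethoxy)-3-(3-methylbut-2-en-1-yl)phenyl]-2-methylbutan-1-one | COc1cc(OCOC)c(CC=C(C)C)c(OCOC)c1C(=O)[C@H](C)CC | intermediate
11 | (2R)-1-[2,4-dihydroxy-6-methoxy-3-(3-methylbut-2-en-1-yl)phenyl]-2-methylbutan-1-one | COc1cc(O)c(CC=C(C)C)c(O)c1C(=O)[C@H](C)CC | intermediate
12 | 2,4-dihydroxy-6-methoxy-5-[(2R)-2-methylbutanoyl]-3-(3-methylbut-2-en-1-yl)benzaldehyde | COc1c(C=O)c(O)c(CC=C(C)C)c(O)c1C(=O)[C@H](C)CC | intermediate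
13 | 6-methoxy-2,4-bis(methoxymethoxy)-5-[(2R)-2-methylbutanoyl]-3-(3-methylbut-2-en-1-yl)benzaldehyde | COc1c(C=O)c(OCOC)c(CC=C(C)C)c(OCOC)c1C(=O)[C@H](C)CC | intermediate
14 | Meldrum's acid (2,2-dimethyl-1,3-dioxane-4,6-dione) | CC1(C)OC(=O)CC(=O)O1 | starting material
15 | 5-{[6-methoxy-2,4-bis(methoxymethoxy)-5-((2R)-2-methylbutanoyl)-3-(3-methylbut-2-en-1-yl)phenyl]methylidene}-2,2-dimethyl-1,3-dioxane-4,6-dione | COc1c(C=C2C(=O)OC(C)(C)OC2=O)c(OCOC)c(CC=C(C)C)c(OCOC)c1C(=O)[C@H](C)CC | intermediate
16 | 5-{[6-methoxy-2,4-bis(methoxymethoxy)-5-((2R)-2-methylbutanoyl)-3-(3-methylbut-2-en-1-yl)phenyl]methyl}-2,2-dimethyl-1,3-dioxane-4,6-dione | COc1c(CC2C(=O)OC(C)(C)OC2=O)c(OCOC)c(CC=C(C)C)c(OCOC)c1C(=O)[C@H](C)CC | intermediate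
17 | 3-[6-methoxy-2,4-bis(methoxymethoxy)-5-((2R)-2-methylbutanoyl)-3-(3-methylbut-2-en-1-yl)phenyl]propanoic acid | COc1c(CCC(=O)O)c(OCOC)c(CC=C(C)C)c(OCOC)c1C(=O)[C@H](C)CC | intermediate
18 | 3-[6-methoxy-2,4-bis(methoxymethoxy)-5-((2R)-2-methylbutanoyl)-3-(3-methylbut-2-en-1-yl)phenyl]propanoyl chloride | COc1c(CCC(=O)Cl)c(OCOC)c(CC=C(C)C)c(OCOC)c1C(=O)[C@H](C)CC | intermediate
19 | methyl 2-methyl-3-oxopentanoate (racemic) | CCC(=O)C(C)C(=O)OC | starting material
20 | lithium (Z)-enolate of methyl 2-methyl-3-oxopentanoate | CC/C(O[Li])=C(\C)C(=O)OC | intermediate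
21 | methyl (2Z)-3-({3-[6-methoxy-2,4-bis(methoxymethoxy)-5-((2R)-2-methylbutanoyl)-3-(3-methylbut-2-en-1-yl)phenyl]propanoyl}oxy)-2-methylpent-2-enoate | CC/C(OC(=O)CCc1c(OCOC)c(CC=C(C)C)c(OCOC)c(C(=O)[C@H](C)CC)c1OC)=C(\C)C(=O)OC | intermediate
22 | 6-ethyl-4-hydroxy-3-{[6-methoxy-2,4-bis(methoxymethoxy)-5-((2R)-2-methylbutanoyl)-3-(3-methylbut-2-en-1-yl)phenyl]methyl}-5-methyl-2H-pyran-2-one | CCc1oc(=O)c(Cc2c(OCOC)c(CC=C(C)C)c(OCOC)c(C(=O)[C@H](C)CC)c2OC)c(O)c1C | intermediate
23 | 3-{[2,4-dihydroxy-6-methoxy-5-((2R)-2-methylbutanoyl)-3-(3-methylbut-2-en-1-yl)phenyl]methyl}-6-ethyl-4-hydroxy-5-methyl-2H-pyran-2-one | CCc1oc(=O)c(Cc2c(O)c(CC=C(C)C)c(O)c(C(=O)[C@H](C)CC)c2OC)c(O)c1C | target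

## Step count and risks

Total step count: 12. Longest linear sequence: 11 steps (1 to 23 through steps 1, 2 and 4–12; step 3 is a one-step branch that joins at step 4, and 19 joins at step 10).

Steps most likely to fail:

1. Step 11 (proposed new method). The C3 enolate may expel the keto-ester enolate and fragment to a ketene faster than it closes the ring. The base may also remove the alpha proton of the aryl ketone, which erodes the configuration, or a gamma proton of the enoate. Fallback by known chemistry, setting out from aldehyde 13 and returning at 22: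
   - The dianion of commercial methyl 3-oxopentanoate (NaH, then n-BuLi, THF, 0 °C) is propionylated at C4 with N-methoxy-N-methylpropanamide to give methyl 4-methyl-3,5-dioxoheptanoate F1.
   - DBU in toluene at 80 °C lactonises F1 with loss of methanol to 6-ethyl-4-hydroxy-5-methyl-2H-pyran-2-one F2.
   - F2, aldehyde 13 and Hantzsch ester with catalytic L-proline in CH2Cl2 at rt should give 22 by Knoevenagel condensation at C3 of the pyrone and conjugate hydride transfer (reductive alkylation of a 4-hydroxypyrone). The bridge carbon then comes from the aldehyde carbon of 13.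

2. Step 10. Acylation may occur at carbon instead of oxygen, or the chelate may be lost so that the E enol ester forms, which cannot cyclise. Fallback setting out from 17 and 19 and returning at 21:
   - 19 is silylated through its sodium chelate (NaH, then Me3SiCl, Et2O, 0 °C) to methyl (2Z)-2-methyl-3-(trimethylsilyloxy)pent-2-enoate F3, whose geometry can be assigned and, if needed, purified before use.
   - 17 is converted with cyanuric fluoride and pyridine (CH2Cl2, 0 °C) to 3-[6-methoxy-2,4-bis(methoxymethoxy)-5-((2R)-2-methylbutanoyl)-3-(3-methylbut-2-en-1-yl)phenyl]propanoyl fluoride F4.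
   - F3 and F4 with a catalytic anhydrous fluoride source (Bu4N Ph3SiF2) in THF at −78 °C should give 21 by fluoride-catalysed O-acyl transfer with loss of Me3SiF. The alkene geometry is then fixed at the silyl stage and not in the acylation event, and no stoichiometric enolate meets the acid halide.

3. Step 4. The base may deprotonate the benzylic-allylic CH2 of the prenyl group instead of the ring, or the hindered aryllithium may take a proton from the amide instead of adding to it. Fallback setting out from 1 and 6 and returning at 11:
   - 6 is converted with oxalyl chloride and catalytic DMF to (R)-2-methylbutanoyl chloride F5.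
   - Friedel–Crafts acylation of 1 with F5 (AlCl3, nitrobenzene–CH2Cl2, 0 °C → rt) gives, after chromatographic removal of the 2,6-dihydroxy-4-methoxy isomer, (2R)-1-(2,4-dihydroxy-6-methoxyphenyl)-2-methylbutan-1-one F6.
   - C-prenylation of F6 with 3 in aqueous KOH at 0 °C should give 11 after separation from the 5-prenyl and O-prenyl isomers. This path uses no organolithium and bypasses steps 1, 2, 4 and 5, at the price of lower regiocontrol.

## Further compounds

F1 | step 11 | methyl 4-methyl-3,5-dioxoheptanoate | CCC(=O)C(C)C(=O)CC(=O)OC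
F2 | step 11 | 6-ethyl-4-hydroxy-5-methyl-2H-pyran-2-one | CCc1oc(=O)cc(O)c1C
F3 | step 10 | methyl (2Z)-2-methyl-3-(trimethylsilyloxy)pent-2-enoate | CC/C(O[Si](C)(C)C)=C(\C)C(=O)OC
F4 | step 10 | 3-[6-methoxy-2,4-bis(methoxymethoxy)-5-((2R)-2-methylbutanoyl)-3-(3-methylbut-2-en-1-yl)phenyl]propanoyl fluoride | COc1c(CCC(=O)F)c(OCOC)c(CC=C(C)C)c(OCOC)c1C(=O)[C@H](C)CC
F5 | step 4 | (R)-2-methylbutanoyl chloride | ClC(=O)[C@H](C)CC
F6 | step 4 | (2R)-1-(2,4-dihydroxy-6-methoxyphenyl)-2-methylbutan-1-one | COc1cc(O)cc(O)c1C(=O)[C@H](C)CC
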